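In chromane numbering (ring A carbocycle, ring B pyranone), the ring-fusion bond C4a–C8a joins C4a, the carbon between the C4 and C5 carbonyls, to C8a, an sp2 carbon at the carboxylic acid oxidation level bearing the ring oxygen O1. It is made by intramolecular O-to-C acyl transfer: in an acyclic β-diketone whose O1 is esterified by a desymmetrised 3-phenylglutarate, C4a attacks the ester carbonyl C8a, and dehydration of the cyclic hemiketal gives ring B with O1 fixed on C8a. The glutarate supplies C8, the benzylic stereocentre and the acid; a vinylogous Dieckmann closure onto the ester at the preformed quaternary C6 completes ring A.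

Key step: step 14

Assumption: in steps 7, 8 and 9 the sense of induction is assigned from the usual models for these controllers; each exists in a mirror-image or pseudo-enantiomeric form that would be used instead, with no other change, if the sense proved opposite. Enolisable compounds are drawn as one tautomer.

Step 1
Reactants: 1 (1S,5S)-(−)-verbenone
Product: 2 (1S,3R)-3-acetyl-2,2-dimethylcyclobutane-1-carboxylic acid (cis-pinononic acid)
Conditions: RuCl3·xH2O (cat.), NaIO4, CCl4/MeCN/H2O, rt
Reagents that add atoms: sodium periodate, [Na+].[O-]I(=O)(=O)=O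
Why: RuO4 formed in situ cleaves the enone C=C (oxidative alkene cleavage) and the resulting α-keto acid loses its carboxyl carbon as CO2, so that both cyclobutane stereocentres come unchanged from 1 in their cis relationship.

Step 2
Reactants: 2 cis-pinononic acid
Product: 3 (1S,3S)-2,2-dimethyl-3-(prop-1-en-2-yl)cyclobutane-1-carboxylic acid
Conditions: Ph3PCH3Br, KOtBu (excess), THF, 0 °C to rt; then aq. HCl
Reagents that add atoms: methyltriphenylphosphonium bromide, C[P+](c1ccccc1)(c1ccccc1)c1ccccc1.[Br-]
Why: Wittig methylenation of the methyl ketone by excess ylide while the carboxylate is inert; low temperature and short contact are chosen to keep the ketone α-stereocentre of the cis-cyclobutane from epimerising.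

Step 3
Reactants: 3 isopropenyl acid
Product: 4 [(1S,3S)-2,2-dimethyl-3-(prop-1-en-2-yl)cyclobutyl]methanol
Conditions: LiAlH4, THF, 0 °C to rt
Reagents that add atoms: none
Why: LiAlH4 reduction of the carboxylic acid to the primary alcohol; the 1,1-disubstituted alkene is inert.

Step 4
Reactants: 4 cyclobutylmethanol
Product: 5 (1S,3S)-1-(iodomethyl)-2,2-dimethyl-3-(prop-1-en-2-yl)cyclobutane
Conditions: I2, PPh3, imidazole, CH2Cl2, 0 °C to rt
Reagents that add atoms: iodine, [I][I]
Why: Appel-type iodination by SN2 displacement of the oxyphosphonium group at the primary carbon, so that no cyclobutylcarbinyl cation (ring expansion) is involved.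

Step 5
Reactants: 5 iodide; 6 methyl acetoacetate (excess)
Product: 7 methyl 2-{[(1R,3S)-2,2-dimethyl-3-(prop-1-en-2-yl)cyclobutyl]methyl}-3-oxobutanoate (both C2 epimers)
Conditions: K2CO3, DMF, 70 °C
Reagents that add atoms: none
Why: C-alkylation (SN2) of the acetoacetate anion by the primary iodide, with 6 in excess to suppress dialkylation; the new α-centre is labile and is erased in step 6.

Step 6
Reactants: 7 alkylated acetoacetate; 8 L-valine tert-butyl ester
Product: 9 methyl (2Z)-3-{[(2S)-1-tert-butoxy-3-methyl-1-oxobutan-2-yl]amino}-2-{[(1R,3S)-2,2-dimethyl-3-(prop-1-en-2-yl)cyclobutyl]methyl}but-2-enoate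
Conditions: BF3·OEt2 (cat.), benzene, reflux, Dean–Stark
Reagents that add atoms: none
Why: Acid-catalysed condensation gives the hydrogen-bonded Z β-enamino ester that carries the valine-derived controller.

Step 7
Reactants: 9 enamino ester; 10 prenyl bromide
Product: 13 methyl (2R)-2-acetyl-2-{[(1R,3S)-2,2-dimethyl-3-(prop-1-en-2-yl)cyclobutyl]methyl}-5-methylhex-4-enoate, via lithiated enamine 11 (not isolated), via imine 12 (not isolated)
Conditions: LiN(iPr)2, toluene, −78 °C; HMPA, then 10, −78 °C; then 1 M aq. HCl, THF, rt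
Reagents that add atoms: water, O
Why: Asymmetric alkylation of a lithiated chiral β-enamino ester: lithium is held between nitrogen and the tert-butyl ester carbonyl so that the isopropyl group shields one face, prenyl bromide (SN2 at its primary carbon) enters from the other to set C6 as R, and hydrolysis of the imine releases the quaternary β-keto ester and the auxiliary.

Step 8
Reactants: 14 3-phenylglutaric anhydride
Product: 15 (3S)-5-methoxy-5-oxo-3-phenylpentanoic acid
Conditions: MeOH, (DHQD)2AQN (cat.), Et2O, −40 °C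
Reagents that add atoms: methanol, CO
Why: Cinchona alkaloid-catalysed alcoholysis desymmetrises the prochiral anhydride by general-base delivery of methanol to one of the two enantiotopic carbonyl groups, which fixes the benzylic centre as S.

Step 9
Reactants: 16 acetaldehyde; 17 (E)-crotylboronic acid pinacol ester
Product: 19 (2R,3S)-3-methylpent-4-en-2-ol, via homoallyl borate 18 (not isolated)
Conditions: (S)-TRIP (cat.), 4 Å MS, toluene, −30 °C; then aqueous work-up
Reagents that add atoms: none
Why: Brønsted acid-catalysed crotylboration through a closed chair (Zimmerman–Traxler) transition state in which the E-crotyl geometry gives the anti relationship and the chiral phosphoric acid, hydrogen-bonded to a boronate oxygen, selects the aldehyde face to give 2R,3S.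

Step 10
Reactants: 19 homoallylic alcohol; 15 hemiester
Product: 20 methyl (2R,3S)-3-methylpent-4-en-2-yl (3R)-3-phenylpentanedioate
Conditions: DCC, DMAP (cat.), CH2Cl2, 0 °C to rt
Reagents that add atoms: none
Why: Steglich esterification of the secondary alcohol by the free carboxyl arm of 15; no stereocentre is α to the activated carbonyl, so none is at risk.

Step 11
Reactants: 20 alkene ester
Product: 22 methyl (2R,3R)-3-methyl-4-oxobutan-2-yl (3R)-3-phenylpentanedioate, via ozonide 21 (not isolated)
Conditions: O3, CH2Cl2, −78 °C; then PPh3, −78 °C to rt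
Reagents that add atoms: ozone, [O-][O+]=O
Why: Ozonolysis of the only alkene with reductive work-up gives the aldehyde under neutral conditions, so that the α-stereocentre and the β-acyloxy group are kept.

Step 12
Reactants: 13 quaternary keto ester; 22 aldehyde
Product: 24 methyl (2R,5RS,6S,7R)-2-{[(1R,3S)-2,2-dimethyl-3-(prop-1-en-2-yl)cyclobutyl]methyl}-5-hydroxy-7-{[(3R)-5-methoxy-5-oxo-3-phenylpentanoyl]oxy}-6-methyl-2-(3-methylbut-2-en-1-yl)-3-oxooctanoate, via lithium enolate 23 (not isolated)
Conditions: LiN(iPr)2, THF, −78 °C; then 22, −78 °C; AcOH quench at −78 °C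
Reagents that add atoms: none
Why: Aldol addition: 13 can enolise only toward its methyl group because C6 is quaternary, and the lithium enolate should add to the aldehyde at −78 °C faster than it deprotonates it; the new carbinol centre is left uncontrolled because step 13 oxidises it.

Step 13
Reactants: 24 β-hydroxy ketone
Product: 25 methyl (2R,6R,7R)-2-{[(1R,3S)-2,2-dimethyl-3-(prop-1-en-2-yl)cyclobutyl]methyl}-7-{[(3R)-5-methoxy-5-oxo-3-phenylpentanoyl]oxy}-6-methyl-2-(3-methylbut-2-en-1-yl)-3,5-dioxooctanoate
Conditions: Dess–Martin periodinane, CH2Cl2, 0 °C to rt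
Reagents that add atoms: none
Why: Dess–Martin oxidation of the β-hydroxy ketone to the β-diketone under neutral, non-epimerising conditions.

Step 14
Reactants: 25 β-diketone
Product: 27 methyl (2R)-2-{[(2R,3R)-6-[(2S)-4-methoxy-4-oxo-2-phenylbutyl]-2,3-dimethyl-4-oxo-3,4-dihydro-2H-pyran-5-yl]carbonyl}-2-{[(1R,3S)-2,2-dimethyl-3-(prop-1-en-2-yl)cyclobutyl]methyl}-5-methylhex-4-enoate, via cyclic hemiketal 26 (not isolated)
Conditions: KOtBu (1.05 equiv), THF, 0 to 40 °C; then AcOH, PPTS, 4 Å MS, CH2Cl2, rt
Reagents that add atoms: none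
Why: One equivalent of base gives the potassium diketonate, whose central carbon C4a adds to the carbonyl carbon C8a of the glutarate ester held on O1 by the O1–C2–C3–C4 chain; this is an aliphatic Baker–Venkataraman-type O-to-C acyl transfer (intramolecular Claisen condensation of a β-acyloxy ketone), closest to the acyl migrations that give 3-acylchromones and to the Claisen cyclisations of β-acyloxy ketones to dihydropyranones. Ring B is closed by the new C4a–C8a bond in a 6-exo-trig attack (ring atoms O1, C2, C3, C4, C4a, C8a), the tetrahedral intermediate being the cyclic hemiketal 26, and the strongly acidic triacylmethane product is the thermodynamic sink that should pull reversible O-acylation or enol-lactonisation onto the C7 ester back. Mild acid then eliminates the hemiketal hydroxyl to the C4a=C8a vinylogous ester, so no new stereocentre remains and C2 and C3 are carried through unchanged (C3 is not enolised by one equivalent of base, and trans is also the more stable arrangement). The step needs C- over O-acylation, no β-elimination of the acyloxy group, and O1 ending on C8a and not on C5: the first rests on the stability of the triacylmethane anion, the second on never exceeding one equivalent of base, the third on delivery of O1 to C8a by the acyl transfer itself while closure on C5 is hindered by the neighbouring quaternary C6.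

Step 15
Reactants: 27 dihydropyranone
Product: 28 methyl (3S)-3-[(2R,3R,6R)-6-{[(1R,3S)-2,2-dimethyl-3-(prop-1-en-2-yl)cyclobutyl]methyl}-5-hydroxy-2,3-dimethyl-6-(3-methylbut-2-en-1-yl)-4,7-dioxo-3,4,6,7-tetrahydro-2H-chromen-8-yl]-3-phenylpropanoate
Conditions: LiN(SiMe3)2 (1.1 equiv), THF, −78 to 0 °C; then 1 M aq. HCl
Reagents that add atoms: none
Why: The base removes the doubly vinylogous C8–H (conjugated through C8a=C4a to the C4 and C5 carbonyls) and the extended enolate acylates at C8 on the C7 methyl ester (vinylogous Dieckmann condensation, 6-exo-trig, helped by the gem-disubstituted C6) to give the acidic enolised trione whose deprotonation drives the closure; C6, set in step 7, becomes the ring stereocentre without being touched.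

Step 16
Reactants: 28 methyl ester
Product: 29 (3S)-3-[(2R,3R,6R)-6-{[(1R,3S)-2,2-dimethyl-3-(prop-1-en-2-yl)cyclobutyl]methyl}-5-hydroxy-2,3-dimethyl-6-(3-methylbut-2-en-1-yl)-4,7-dioxo-3,4,6,7-tetrahydro-2H-chromen-8-yl]-3-phenylpropanoic acid
Conditions: LiOH·H2O, THF/H2O, 0 °C to rt; then 1 M aq. HCl to pH 3
Reagents that add atoms: lithium hydroxide, [Li+].[OH-]
Why: Saponification of the unhindered methyl ester while the core is protected as its delocalised enolate (no second deprotonation at C3, so ring B should neither open nor epimerise), any enol lactone between the C7 enol and the side chain being opened as well; acidification gives the acid.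

Compound list
1 | (1S,5S)-(−)-verbenone | O=C1C=C(C)[C@@H]2C[C@H]1C2(C)C | starting material
2 | (1S,3R)-3-acetyl-2,2-dimethylcyclobutane-1-carboxylic acid | CC(=O)[C@@H]1C[C@H](C(=O)O)C1(C)C | intermediate
3 | (1S,3S)-2,2-dimethyl-3-(prop-1-en-2-yl)cyclobutane-1-carboxylic acid | C=C(C)[C@@H]1C[C@H](C(=O)O)C1(C)C | intermediate
4 | [(1S,3S)-2,2-dimethyl-3-(prop-1-en-2-yl)cyclobutyl]methanol | C=C(C)[C@@H]1C[C@H](CO)C1(C)C | intermediate
5 | (1S,3S)-1-(iodomethyl)-2,2-dimethyl-3-(prop-1-en-2-yl)cyclobutane | C=C(C)[C@@H]1C[C@H](CI)C1(C)C | intermediate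
6 | methyl acetoacetate | CC(=O)CC(=O)OC | starting material
7 | methyl 2-{[(1R,3S)-2,2-dimethyl-3-(prop-1-en-2-yl)cyclobutyl]methyl}-3-oxobutanoate (C2 epimers) | C=C(C)[C@@H]1C[C@H](CC(C(C)=O)C(=O)OC)C1(C)C | intermediate
8 | L-valine tert-butyl ester | N[C@@H](C(C)C)C(=O)OC(C)(C)C | starting material
9 | Z β-enamino ester of 7 with 8 | C=C(C)[C@@H]1C[C@H](C/C(C(=O)OC)=C(\C)N[C@@H](C(C)C)C(=O)OC(C)(C)C)C1(C)C | intermediate
10 | prenyl bromide (1-bromo-3-methylbut-2-ene) | CC(C)=CCBr | starting material
11 | N-lithio derivative of 9 (not isolated) | C=C(C)[C@@H]1C[C@H](C/C(C(=O)OC)=C(\C)N([Li])[C@@H](C(C)C)C(=O)OC(C)(C)C)C1(C)C | intermediate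
12 | N-[(2S)-1-tert-butoxy-3-methyl-1-oxobutan-2-yl] imine of 13 (not isolated) | C=C(C)[C@@H]1C[C@H](C[C@@](C(C)=N[C@@H](C(C)C)C(=O)OC(C)(C)C)(CC=C(C)C)C(=O)OC)C1(C)C | intermediate
13 | methyl (2R)-2-acetyl-2-{[(1R,3S)-2,2-dimethyl-3-(prop-1-en-2-yl)cyclobutyl]methyl}-5-methylhex-4-enoate | C=C(C)[C@@H]1C[C@H](C[C@@](C(C)=O)(CC=C(C)C)C(=O)OC)C1(C)C | intermediate
14 | 3-phenylglutaric anhydride | O=C1CC(c2ccccc2)CC(=O)O1 | starting material
15 | (3S)-5-methoxy-5-oxo-3-phenylpentanoic acid | OC(=O)C[C@@H](CC(=O)OC)c1ccccc1 | intermediate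
16 | acetaldehyde | CC=O | starting material
17 | (E)-crotylboronic acid pinacol ester | C/C=C/CB1OC(C)(C)C(C)(C)O1 | starting material
18 | 2-{[(2R,3S)-3-methylpent-4-en-2-yl]oxy}-4,4,5,5-tetramethyl-1,3,2-dioxaborolane (not isolated) | C=C[C@H](C)[C@@H](C)OB1OC(C)(C)C(C)(C)O1 | intermediate
19 | (2R,3S)-3-methylpent-4-en-2-ol (anti) | C=C[C@H](C)[C@@H](C)O | intermediate
20 | methyl (2R,3S)-3-methylpent-4-en-2-yl (3R)-3-phenylpentanedioate | C=C[C@H](C)[C@@H](C)OC(=O)C[C@@H](CC(=O)OC)c1ccccc1 | intermediate
21 | secondary ozonide (1,2,4-trioxolane) of 20 (not isolated) | O1OC(OC1)[C@H](C)[C@@H](C)OC(=O)C[C@@H](CC(=O)OC)c1ccccc1 | intermediate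
22 | methyl (2R,3R)-3-methyl-4-oxobutan-2-yl (3R)-3-phenylpentanedioate | O=C[C@H](C)[C@@H](C)OC(=O)C[C@@H](CC(=O)OC)c1ccccc1 | intermediate
23 | lithium enolate of 13 on the methyl ketone side (not isolated) | C=C(C)[C@@H]1C[C@H](C[C@@](C(=C)O[Li])(CC=C(C)C)C(=O)OC)C1(C)C | intermediate
24 | aldol adduct, 5-hydroxy-3-oxooctanoate (both C5 epimers) | C=C(C)[C@@H]1C[C@H](C[C@@](C(=O)CC(O)[C@H](C)[C@@H](C)OC(=O)C[C@@H](CC(=O)OC)c2ccccc2)(CC=C(C)C)C(=O)OC)C1(C)C | intermediate
25 | β-diketone, 3,5-dioxooctanoate carrying the O1 glutarate | C=C(C)[C@@H]1C[C@H](C[C@@](C(=O)CC(=O)[C@H](C)[C@@H](C)OC(=O)C[C@@H](CC(=O)OC)c2ccccc2)(CC=C(C)C)C(=O)OC)C1(C)C | intermediate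
26 | cyclic hemiketal, 6-hydroxy-tetrahydropyran-4-one formed by the C4a–C8a bond (not isolated) | C=C(C)[C@@H]1C[C@H](C[C@@](C(=O)C2C(=O)[C@H](C)[C@@H](C)OC2(O)C[C@@H](CC(=O)OC)c2ccccc2)(CC=C(C)C)C(=O)OC)C1(C)C | intermediate
27 | (2R,3R)-2,3-dimethyl-2,3-dihydro-4H-pyran-4-one with the C5 acyl group and the C6 (2S)-4-methoxy-4-oxo-2-phenylbutyl group | C=C(C)[C@@H]1C[C@H](C[C@@](C(=O)C2=C(C[C@@H](CC(=O)OC)c3ccccc3)O[C@H](C)[C@@H](C)C2=O)(CC=C(C)C)C(=O)OC)C1(C)C | intermediate
28 | methyl ester of the target | C=C(C)[C@@H]1C[C@H](C[C@@]2(CC=C(C)C)C(=O)C([C@@H](CC(=O)OC)c3ccccc3)=C3O[C@H](C)[C@@H](C)C(=O)C3=C2O)C1(C)C | intermediate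
29 | CNP0103716.3 | C=C(C)[C@@H]1C[C@H](C[C@@]2(CC=C(C)C)C(=O)C([C@@H](CC(=O)O)c3ccccc3)=C3O[C@H](C)[C@@H](C)C(=O)C3=C2O)C1(C)C | target

Total step count: 16. Longest linear sequence: 12 steps (steps 1–7 and 12–16).

Steps most likely to fail

Step 14. The diketonate may add too slowly to the unactivated secondary-alkyl ester, so that enol-lactonisation onto the C7 ester, β-elimination of the acyloxy group, or closure of O1 onto C5 takes over. The fallback sets out from 24 and comes back at 27. Silylation of the carbinol of 24 (Et3SiOTf, 2,6-lutidine, CH2Cl2, −78 °C) gives the triethylsilyl ether F1. LiN(SiMe3)2 (THF, −78 to −20 °C) then forms the enolate of the C5 ketone, which can only form toward C4a. This simple ketone enolate closes the same C4a–C8a bond by Claisen-type cyclisation onto the O1 ester, giving the hemiketal F2 (not isolated). PPTS dehydrates it to the 4-triethylsilyloxy dihydropyran F3, HF·pyridine frees the carbinol F4, and Dess–Martin oxidation at C4 gives 27.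

Step 7. Facial discrimination may be incomplete, or alkylation slow, at the hindered α-carbon, which would erode the configuration at C6. The fallback sets out from 7 and comes back at 13. Direct prenylation of 7 (K2CO3, 10, acetone, reflux) gives 13 together with its C2 epimer F5. The two are diastereomers because of the cyclobutane and are separated by preparative HPLC.

Step 15. Acylation at the hindered C7 ester may be slow, and competing deprotonation at C3 could then open ring B by β-elimination and scramble C2. The fallback sets out from 24 and comes back at 28. The silyl ether F1 is converted into the 4-triethylsilyloxy dihydropyran F3 as described above. F3 has no C4 carbonyl, so ring B cannot open and the C8 anion is more nucleophilic. LiN(SiMe3)2 closes ring A onto the C7 ester to give the silyl ether F6, HF·pyridine gives the carbinol F7, and Dess–Martin oxidation at C4 gives 28.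

Further compounds
F1 | step 14 | O-triethylsilyl ether of 24 | C=C(C)[C@@H]1C[C@H](C[C@@](C(=O)CC(O[Si](CC)(CC)CC)[C@H](C)[C@@H](C)OC(=O)C[C@@H](CC(=O)OC)c2ccccc2)(CC=C(C)C)C(=O)OC)C1(C)C
F2 | step 14 | cyclic hemiketal from F1 (not isolated) | C=C(C)[C@@H]1C[C@H](C[C@@](C(=O)C2C(O[Si](CC)(CC)CC)[C@H](C)[C@@H](C)OC2(O)C[C@@H](CC(=O)OC)c2ccccc2)(CC=C(C)C)C(=O)OC)C1(C)C
F3 | step 14 | 4-triethylsilyloxy-3,4-dihydro-2H-pyran analogue of 27 (C4 carbinol level) | C=C(C)[C@@H]1C[C@H](C[C@@](C(=O)C2=C(C[C@@H](CC(=O)OC)c3ccccc3)O[C@H](C)[C@@H](C)C2O[Si](CC)(CC)CC)(CC=C(C)C)C(=O)OC)C1(C)C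
F4 | step 14 | 4-hydroxy-3,4-dihydro-2H-pyran analogue of 27 | C=C(C)[C@@H]1C[C@H](C[C@@](C(=O)C2=C(C[C@@H](CC(=O)OC)c3ccccc3)O[C@H](C)[C@@H](C)C2O)(CC=C(C)C)C(=O)OC)C1(C)C
F5 | step 7 | C2 epimer of 13, methyl (2S)-2-acetyl-2-{[(1R,3S)-2,2-dimethyl-3-(prop-1-en-2-yl)cyclobutyl]methyl}-5-methylhex-4-enoate | C=C(C)[C@@H]1C[C@H](C[C@](C(C)=O)(CC=C(C)C)C(=O)OC)C1(C)C
F6 | step 15 | 4-triethylsilyloxy analogue of 28 (C4 carbinol level) | C=C(C)[C@@H]1C[C@H](C[C@@]2(CC=C(C)C)C(=O)C([C@@H](CC(=O)OC)c3ccccc3)=C3O[C@H](C)[C@@H](C)C(O[Si](CC)(CC)CC)C3=C2O)C1(C)C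
F7 | step 15 | 4-hydroxy analogue of 28 | C=C(C)[C@@H]1C[C@H](C[C@@]2(CC=C(C)C)C(=O)C([C@@H](CC(=O)OC)c3ccccc3)=C3O[C@H](C)[C@@H](C)C(O)C3=C2O)C1(C)C
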